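**Assumption:** the target has no stereocentre and no stereogenic double bond, so "single enantiomer" is read as the one achiral compound drawn; 5-heptylresorcinol and 2-bromo-4,5-dimethoxybenzoic acid are taken as catalogue compounds.

## Retrosynthetic overview

1. Target ⇐ one-pot BBr3 unmasking of a tri-O-methyl tert-butyl ester (three ArOMe and CO2t-Bu).
2. Key disconnection: the benzylic CH2–aryl bond, made by palladium-catalysed γ-arylation of the zinc dienolate of a preformed 2-methylchromone with an ortho-bromobenzoate. This replaces the usual acetophenone + homophthalate diketone assembly; the chromone methyl group becomes the CH2 bridge.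
3. 2-Methylchromone ⇐ o-hydroxyacetophenone + amide acetal (enaminone annulation); acetophenone ⇐ 5-heptylresorcinol by C-acetylation and para-O-methylation.
4. Aryl bromide ⇐ 2-bromo-4,5-dimethoxybenzoic acid by tert-butyl esterification.
5. Ring order: both benzene rings are bought; the pyranone ring is the only ring formed, before the fragment union; no stereocentre arises.

## Route

Step 1
Reactants: 1 5-heptylbenzene-1,3-diol (5-heptylresorcinol)
Product: 2 1-(2-heptyl-4,6-dihydroxyphenyl)ethan-1-one
Conditions: AcOH (1.2 equiv), BF3·OEt2 as solvent, 90 °C; then aq. NaOAc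
Reagents that add atoms: acetic acid, CC(=O)O
Why: Friedel–Crafts (Nencki-type) C-acylation goes to the ring position para to one hydroxyl and ortho to the other, as with orcinol, giving the hydrogen-bonded o-hydroxy ketone; the site between the two hydroxyls is the minor one.

Step 2
Reactants: 2 1-(2-heptyl-4,6-dihydroxyphenyl)ethan-1-one
Product: 3 1-(2-heptyl-6-hydroxy-4-methoxyphenyl)ethan-1-one
Conditions: MeI (1.1 equiv), K2CO3, acetone, 56 °C
Reagents that add atoms: iodomethane, CI
Why: Williamson ether synthesis is selective for the para-hydroxyl because the ortho-hydroxyl is held in a hydrogen bond to the ketone and is far less nucleophilic.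

Step 3
Reactants: 3 1-(2-heptyl-6-hydroxy-4-methoxyphenyl)ethan-1-one
Product: 5 5-heptyl-7-methoxy-2-methyl-4H-chromen-4-one, via enaminone 4 (not isolated)
Conditions: MeC(OMe)2NMe2 (2 equiv), toluene, 110 °C; then AcOH, 80 °C
Reagents that add atoms: N,N-dimethylacetamide dimethyl acetal, CC(OC)(OC)N(C)C
Why: Amide-acetal condensation on the acetyl methyl gives the enaminone, and acid-promoted intramolecular oxa-Michael addition with loss of dimethylamine (enaminone chromone annulation) closes the pyranone ring with the 2-methyl group in place.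

Step 4
Reactants: 6 2-bromo-4,5-dimethoxybenzoic acid
Product: 7 tert-butyl 2-bromo-4,5-dimethoxybenzoate
Conditions: Cl3CC(=NH)Ot-Bu (2 equiv), BF3·OEt2 (5 mol %), CH2Cl2–cyclohexane, rt
Reagents that add atoms: tert-butyl 2,2,2-trichloroacetimidate, CC(C)(C)OC(=N)C(Cl)(Cl)Cl
Why: Acid-catalysed imidate esterification tert-butylates the hindered acid, giving an ester that resists enolate attack in step 5 and is cleaved by BBr3 in step 6.

Step 5
Reactants: 5 5-heptyl-7-methoxy-2-methyl-4H-chromen-4-one (1.2 equiv); 7 tert-butyl 2-bromo-4,5-dimethoxybenzoate (1.0 equiv)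
Product: 10 tert-butyl 2-[(5-heptyl-7-methoxy-4-oxo-4H-chromen-2-yl)methyl]-4,5-dimethoxybenzoate, via lithium dienolate 8 (not isolated), via chlorozinc dienolate 9 (not isolated)
Conditions: LiN(SiMe3)2 (1.25 equiv), THF, −78 °C; ZnCl2 (1.3 equiv), −78 °C to rt; then 7, Pd2(dba)3 (2.5 mol %), XPhos (10 mol %), THF, 60 °C
Reagents that add atoms: none
Why: Proposed new method: LiN(SiMe3)2 removes a proton from the 2-methyl group (vinylogous to the C4 ketone), ZnCl2 converts the lithium dienolate into a soft zinc dienolate that tolerates the ester and does not self-condense, and after oxidative addition of 7 to zerovalent palladium and transmetalation, reductive elimination occurs at the exocyclic carbon because only that site restores the aromatic pyranone; the closest known reactions are the palladium-catalysed α-arylation of zinc enolates (Negishi-type coupling of Reformatsky reagents), the γ-arylation of dienolates and the benzylic arylation of 2-methylazines.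

Step 6
Reactants: 10 tert-butyl 2-[(5-heptyl-7-methoxy-4-oxo-4H-chromen-2-yl)methyl]-4,5-dimethoxybenzoate
Product: 11 2-[(5-heptyl-7-hydroxy-4-oxo-4H-chromen-2-yl)methyl]-4,5-dihydroxybenzoic acid
Conditions: BBr3 (8 equiv), CH2Cl2, −78 °C to rt; then H2O, 0 °C
Reagents that add atoms: none
Why: Lewis-acid ether cleavage: BBr3 demethylates the three aryl methyl ethers by bromide SN2 attack on the O-methyl groups and ionises the tert-butyl ester, and hydrolysis of the borates on work-up frees the catechol, phenol and acid; every open ring position is flanked by two substituents, so tert-butylation of the rings is disfavoured.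

## Compound list

1 | 5-heptylbenzene-1,3-diol (5-heptylresorcinol) | CCCCCCCc1cc(O)cc(O)c1 | starting material
2 | 1-(2-heptyl-4,6-dihydroxyphenyl)ethan-1-one | CCCCCCCc1cc(O)cc(O)c1C(C)=O | intermediate
3 | 1-(2-heptyl-6-hydroxy-4-methoxyphenyl)ethan-1-one | CCCCCCCc1cc(OC)cc(O)c1C(C)=O | intermediate
4 | (E)-3-(dimethylamino)-1-(2-heptyl-6-hydroxy-4-methoxyphenyl)but-2-en-1-one (enaminone, not isolated) | CCCCCCCc1cc(OC)cc(O)c1C(=O)/C=C(\C)N(C)C | intermediate
5 | 5-heptyl-7-methoxy-2-methyl-4H-chromen-4-one | CCCCCCCc1cc(OC)cc2oc(C)cc(=O)c12 | intermediate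
6 | 2-bromo-4,5-dimethoxybenzoic acid | COc1cc(Br)c(C(=O)O)cc1OC | starting material
7 | tert-butyl 2-bromo-4,5-dimethoxybenzoate | COc1cc(Br)c(C(=O)OC(C)(C)C)cc1OC | intermediate
8 | lithium 5-heptyl-7-methoxy-2-methylidene-2H-chromen-4-olate (lithium dienolate, not isolated) | [Li]OC1=CC(=C)Oc2cc(OC)cc(CCCCCCC)c12 | intermediate
9 | chlorozinc 5-heptyl-7-methoxy-2-methylidene-2H-chromen-4-olate (chlorozinc dienolate, not isolated) | Cl[Zn]OC1=CC(=C)Oc2cc(OC)cc(CCCCCCC)c12 | intermediate
10 | tert-butyl 2-[(5-heptyl-7-methoxy-4-oxo-4H-chromen-2-yl)methyl]-4,5-dimethoxybenzoate | CCCCCCCc1cc(OC)cc2oc(Cc3cc(OC)c(OC)cc3C(=O)OC(C)(C)C)cc(=O)c12 | intermediate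
11 | 2-[(5-heptyl-7-hydroxy-4-oxo-4H-chromen-2-yl)methyl]-4,5-dihydroxybenzoic acid | CCCCCCCc1cc(O)cc2oc(Cc3cc(O)c(O)cc3C(=O)O)cc(=O)c12 | target

## Step count and risks

Total step count: 6. Longest linear sequence: 5 steps (1 → 2 → 3 → 5 → 10 → 11; step 4 is on the side branch).

**Most likely to fail, first: step 5 (the γ-arylation).** It may give arylation at C3, a second arylation at the now more acidic CH2, or stall at transmetalation. The fallback reverses the polarity of the union and sets out from 5 (with 7 as the aryl source).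
- SeO2 in refluxing 1,4-dioxane oxidises the activated 2-methyl group of 5 to 5-heptyl-7-methoxy-4-oxo-4H-chromene-2-carbaldehyde F1.
- Bromide 7 is converted with i-PrMgCl·LiCl (THF, −20 °C) into [2-(tert-butoxycarbonyl)-4,5-dimethoxyphenyl]magnesium chloride F2.
- F2 adds to the aldehyde of F1 at −40 °C to give the chloromagnesium alkoxide of tert-butyl 2-[(5-heptyl-7-methoxy-4-oxo-4H-chromen-2-yl)(hydroxy)methyl]-4,5-dimethoxybenzoate F3.
- On warming, F3 closes onto the neighbouring ester with loss of tert-butoxide to give the racemic phthalide 3-(5-heptyl-7-methoxy-4-oxo-4H-chromen-2-yl)-5,6-dimethoxy-2-benzofuran-1(3H)-one F4.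
- Zinc dust in AcOH (60 °C) cleaves the benzylic, chromone-activated C–O bond reductively (vinylogous α-acyloxy ketone reduction), which also removes the stereocentre, giving 2-[(5-heptyl-7-methoxy-4-oxo-4H-chromen-2-yl)methyl]-4,5-dimethoxybenzoic acid F5.
- BBr3 under the conditions of step 6 removes the three methyl groups, so the fallback comes back to the route at the target 11.

**Second: step 1 (regiochemistry of the acetylation).** The 2-acyl isomer (between the hydroxyls) or diacylation may compete. The fallback sets out from 1 and replaces steps 1 and 2.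
- Exhaustive methylation (Me2SO4, K2CO3, acetone) gives 1-heptyl-3,5-dimethoxybenzene F6.
- Friedel–Crafts acetylation (AcCl, AlCl3, CH2Cl2, 0 °C) takes place para to one methoxy group and next to the alkyl chain, not at the crowded site between the two methoxy groups, giving 1-(2-heptyl-4,6-dimethoxyphenyl)ethan-1-one F7.
- BCl3 (CH2Cl2, −78 to 0 °C) removes only the methyl group ortho to the chelating ketone and delivers 3, where the route resumes.

**Third: step 3 (chromone annulation).** The ketone is flanked by two ortho substituents, and the amide acetal may O-methylate the phenol instead of condensing. The fallback sets out from 3.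
- Ac2O, pyridine and DMAP give 2-acetyl-3-heptyl-5-methoxyphenyl acetate F8.
- KOt-Bu in THF (0 °C to rt) effects the Baker–Venkataraman acyl shift to 1-(2-heptyl-6-hydroxy-4-methoxyphenyl)butane-1,3-dione F9.
- Catalytic H2SO4 in AcOH (80 °C) cyclodehydrates F9 to 5, where the route resumes.

## Further compounds

F1 | step 5 | 5-heptyl-7-methoxy-4-oxo-4H-chromene-2-carbaldehyde | CCCCCCCc1cc(OC)cc2oc(C=O)cc(=O)c12
F2 | step 5 | [2-(tert-butoxycarbonyl)-4,5-dimethoxyphenyl]magnesium chloride | COc1cc([Mg]Cl)c(C(=O)OC(C)(C)C)cc1OC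
F3 | step 5 | chloromagnesium alkoxide of tert-butyl 2-[(5-heptyl-7-methoxy-4-oxo-4H-chromen-2-yl)(hydroxy)methyl]-4,5-dimethoxybenzoate (racemic) | CCCCCCCc1cc(OC)cc2oc(C(O[Mg]Cl)c3cc(OC)c(OC)cc3C(=O)OC(C)(C)C)cc(=O)c12
F4 | step 5 | 3-(5-heptyl-7-methoxy-4-oxo-4H-chromen-2-yl)-5,6-dimethoxy-2-benzofuran-1(3H)-one (racemic) | O=C1OC(c2cc(=O)c3c(CCCCCCC)cc(OC)cc3o2)c2cc(OC)c(OC)cc12
F5 | step 5 | 2-[(5-heptyl-7-methoxy-4-oxo-4H-chromen-2-yl)methyl]-4,5-dimethoxybenzoic acid | CCCCCCCc1cc(OC)cc2oc(Cc3cc(OC)c(OC)cc3C(=O)O)cc(=O)c12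
F6 | step 1 | 1-heptyl-3,5-dimethoxybenzene | CCCCCCCc1cc(OC)cc(OC)c1
F7 | step 1 | 1-(2-heptyl-4,6-dimethoxyphenyl)ethan-1-one | CCCCCCCc1cc(OC)cc(OC)c1C(C)=O
F8 | step 3 | 2-acetyl-3-heptyl-5-methoxyphenyl acetate | CCCCCCCc1cc(OC)cc(OC(C)=O)c1C(C)=O
F9 | step 3 | 1-(2-heptyl-6-hydroxy-4-methoxyphenyl)butane-1,3-dione | CCCCCCCc1cc(OC)cc(O)c1C(=O)CC(C)=O
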